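In a one-step world the ledger has a single line: one first end group and one second end group leave, and one link appears.

- Tuesday's: first end groups 0.15 M; second end groups 0.95 equiv; run made earlier
- flask: first end groups 0.10 M; second end groups 0.950 equiv; time 8.0 d

- Tuesday's (time / h: first end groups / %, links / %): 1.50: 10.6, 89.4; 3.00: 6.8, 92.8; 5.00: 5.7, 94.2; 10.0: 4.7, 94.3; 20.0: 4.8, 95.1

(readings scatter by 0.3 percentage points)

- which holds at 8.0 d: what has brought the reaction to rest, or that it has not come to rest (all of the first end groups has reacted / it is still moving / the second end groups has run out first)
- share of the first end groups used up at 8.0 d
- links at 8.0 d, in percent of the first end groups charged

- the numbers in the tables scatter with a standard deviation of 0.3 percentage points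
- the reaction counts as stopped when no species that holds the first end groups changes by six tenths of a point or more over the second half of the time

Tuesday's run keeps those books. At 20.0 h, links at 95.1% plus first end groups at 4.8% make 99.9% of the charge, so I need no second entry. Second end groups are the limiting reagent there: their 0.95 equiv pays for 95.0% links, and the links reading stands at that figure within the scatter of 0.3 percentage points.

For the new flask I freeze that closing balance as C = 95.0%, the link ceiling: the smaller of one and the equivalents of second end groups, as a share of the first end groups charged. In this one-step ledger, with the equivalents held, dilution touches the clock, not the closing balance. If a step takes one of each group, then at equal equivalents its pace scales with concentration, so the rest that Tuesday's readings show by 10.0 h moves by my estimate to about 15.0 h at 0.10 M, far shorter than 8.0 d. I book links and conversion at 95.0% each, with 5.00% of the first end groups left over.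

The forecast gives 95% links (94.2% to 95.6%) and 95% conversion (94.3% to 95.6%), with the verdict "the second end groups has run out first", reading that the “second end groups are used up”.

At 8.0 d the flask gives 95.0% links and 95.0% conversion: the second end groups has run out first, with 0% of them left.

    first end groups + second end groups → links + by-product (k = 0.870 L mol⁻¹ min⁻¹)

At 0.00781 d the half-life of first end groups by this step is 0.28 h, far shorter than 8.0 d, and at 0.800 d the flask holds 0.0335% of its second end groups, with links at 95.0% against the ceiling C = 95.0%. The same flask charged with 0.380 equiv of second end groups has C = 38.0%, and at 8.0 d it holds 0% of them and 38.0% links.

(The readings stem from a simulated flask for substances that don't exist, and the scatter is random.)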